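**Plan**
- Numbering: tetralone C1 (C=O), C2, C3, C4 (stereocentre), C4a, C5 (OH) to C8 (OH), C8a; naphthyl C1' (bonded to C4), C4' (OH), C8' (OMe).
- Retrosynthesis: O8 is masked as a benzyl ether, then ring B is cut at C4–C4a and at C2–C3. This leaves an α-bromoacetophenone (C4a, C8a, C1, C2) and a 4-vinyl-1-naphthol (C3, C4); the vinyl–C1' bond is cut back to a bromonaphthol and a vinylboronate.
- Enabling feature: C4 lies para to the C4' hydroxyl across the naphthalene ring, so a cation at C4 is simply a protonated, neutral p-quinone methide. C4a lies ortho to the free C5 hydroxyl, so it is the arene carbon that can add to the methide carbon through the six-membered ring B.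
- Forward order: the two arenes are made separately (four and two steps). One photoredox/chiral-acid operation then forms C2–C3 and closes ring B at C4–C4a, and hydrogenolysis of the benzyl ether finishes the route.
- Stereochemistry: the single stereocentre C4 (R) is set during ring closure by a chiral phosphoric acid and is not touched afterwards.

Key step: step 7

Assumption: the TRIP enantiomer that delivers (4R) is the one used; the facial sense of a new reaction cannot be fixed on paper.

Abbreviations: TRIP = 3,3'-bis(2,4,6-triisopropylphenyl)-1,1'-binaphthyl-2,2'-diyl hydrogen phosphate; ppy = 2-phenylpyridinato; TIPS = triisopropylsilyl; SPhos = 2-dicyclohexylphosphino-2',6'-dimethoxybiphenyl.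

**Route**

Step 1
Reactants: 1 1-(2,5-dihydroxyphenyl)ethanone (2',5'-dihydroxyacetophenone)
Product: 2 1-[2-hydroxy-5-(triisopropylsilyloxy)phenyl]ethanone
Conditions: TIPSCl (1.05 equiv), imidazole, DMF, 0 °C to rt
Reagents that add atoms: triisopropylsilyl chloride, CC(C)[Si](Cl)(C(C)C)C(C)C
Why: Imidazole-mediated O-silylation of a phenol; the 2-OH is hydrogen-bonded to the acetyl carbonyl and flanked by it, so the bulky silyl chloride should take only the free 5-OH.

Step 2
Reactants: 2 1-[2-hydroxy-5-(triisopropylsilyloxy)phenyl]ethanone
Product: 3 1-[2-(benzyloxy)-5-(triisopropylsilyloxy)phenyl]ethanone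
Conditions: BnBr, K2CO3, acetone, reflux
Reagents that add atoms: benzyl bromide, BrCc1ccccc1
Why: Williamson ether synthesis on the remaining (chelated) phenol, with the hindered aryl TIPS ether expected to withstand anhydrous carbonate in acetone.

Step 3
Reactants: 3 1-[2-(benzyloxy)-5-(triisopropylsilyloxy)phenyl]ethanone
Product: 4 1-[2-(benzyloxy)-5-(triisopropylsilyloxy)phenyl]-2-bromoethanone
Conditions: CuBr2 (2.1 equiv), EtOAc/CHCl3 1:1, reflux
Reagents that add atoms: CuBr2, Br[Cu]Br
Why: CuBr2 α-bromination of an aryl methyl ketone through its enol (King–Ostrum conditions), which stops at the monobromide and is routinely used on 2,5-dialkoxyacetophenones without ring bromination.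

Step 4
Reactants: 4 1-[2-(benzyloxy)-5-(triisopropylsilyloxy)phenyl]-2-bromoethanone
Product: 5 1-[2-(benzyloxy)-5-hydroxyphenyl]-2-bromoethanone
Conditions: KHF2, MeOH, rt
Reagents that add atoms: none
Why: Bifluoride desilylation of an aryl silyl ether under weakly acidic conditions, chosen because neither a phenoxide nor a nucleophilic amine is present to alkylate or displace the α-bromoketone.

Step 5
Reactants: 6 5-methoxynaphthalen-1-ol
Product: 7 4-bromo-5-methoxynaphthalen-1-ol
Conditions: NBS (1.0 equiv), MeCN, −20 to 0 °C, dark
Reagents that add atoms: N-bromosuccinimide, O=C1CCC(=O)N1Br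
Why: Electrophilic aromatic bromination; NBS in acetonitrile brominates 1-naphthols and 1-alkoxynaphthalenes para to oxygen, and the free OH outranks OMe as director, so C4 should be preferred over C8 and C2.

Step 6
Reactants: 7 4-bromo-5-methoxynaphthalen-1-ol; 8 2-ethenyl-4,4,5,5-tetramethyl-1,3,2-dioxaborolane (vinylboronic acid pinacol ester)
Product: 9 4-ethenyl-5-methoxynaphthalen-1-ol
Conditions: Pd(OAc)2 (3 mol%), SPhos (6 mol%), K3PO4, 1,4-dioxane/H2O 5:1, BHT (trace), 80 °C
Reagents that add atoms: vinylboronic acid pinacol ester 8, C=CB1OC(C)(C)C(C)(C)O1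
Why: Suzuki–Miyaura coupling in which zerovalent palladium carrying the electron-rich biarylphosphine inserts into the hindered, electron-rich C–Br bond; free phenols are tolerated under aqueous phosphate, and the radical inhibitor with cold storage should keep the vinylnaphthol from polymerising.

Step 7
Reactants: 5 1-[2-(benzyloxy)-5-hydroxyphenyl]-2-bromoethanone; 9 4-ethenyl-5-methoxynaphthalen-1-ol
Product: 11 (4R)-8-(benzyloxy)-5-hydroxy-4-(4-hydroxy-8-methoxynaphthalen-1-yl)-3,4-dihydronaphthalen-1(2H)-one, via p-quinone methide 10 (not isolated)
Conditions: fac-Ir(ppy)3 (1 mol%), TRIP (10 mol%, the enantiomer that delivers the drawn configuration), 2,6-di-tert-butyl-4-methylpyridine (1.2 equiv), degassed CH2Cl2, 450 nm LEDs, −20 °C, 9 added over 4 h to 5 (1.3 equiv); then dark, −20 °C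
Reagents that add atoms: none
Why: Proposed new method: excited fac-Ir(ppy)3 reduces bromoketone 5 to an electrophilic α-keto radical that adds to the unsubstituted vinyl carbon of 9 (C2–C3), the 4-hydroxynaphthylmethyl radical is oxidised by the tetravalent iridium species and loses the phenolic proton to give p-quinone methide 10, and 10 closes ring B inside the chiral phosphoric acid complex. The closest known reaction types are the racemic photoredox [4+2] annulation of α-bromoacetophenones with styrenes to 4-aryl-1-tetralones, photoredox radical additions to vinylphenols that pass through quinone methides, and chiral-phosphoric-acid-catalysed Friedel–Crafts 1,6-additions of phenols to p-quinone methides; their merger in one asymmetric operation is what is new. Ring B closes by a 6-exo-trig intramolecular Friedel–Crafts 1,6-addition of C4a onto the exocyclic methide carbon C4, driven by rearomatisation of the naphthol and of the phenol ring. The C4 stereocentre is set in this C–C bond formation by the catalyst, whose P=O accepts a hydrogen bond from the C5 OH while its P–OH donates to the quinone-methide carbonyl, so that the 2,4,6-triisopropylphenyl walls leave one face of C4 open. Regioselectivity of the radical addition follows from benzylic stabilisation, only C4a can reach C4 through a six-membered ring, and the oxygen-bonded alternatives (benzylic bromide, cyclic enol ether, aryl ether) should re-ionise under the acid and drain to the C–C bonded product. The hindered pyridine takes up HBr while leaving most of the phosphoric acid protonated, which suppresses racemic strong-acid closure, and slow addition of 9 at low temperature limits its acid-induced oligomerisation.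

Step 8
Reactants: 11 (4R)-8-(benzyloxy)-5-hydroxy-4-(4-hydroxy-8-methoxynaphthalen-1-yl)-3,4-dihydronaphthalen-1(2H)-one
Product: 12 (4R)-5,8-dihydroxy-4-(4-hydroxy-8-methoxynaphthalen-1-yl)-3,4-dihydronaphthalen-1(2H)-one
Conditions: H2 (1 atm), 10% Pd/C, EtOAc, rt
Reagents that add atoms: none
Why: Catalytic hydrogenolysis of a benzyl aryl ether, which at 1 atm is faster than reduction of the aryl ketone (hydrogen-bonded to the freed C8 OH afterwards) and, being neutral, leaves the C4 stereocentre untouched.

**Compound list**
1 | 1-(2,5-dihydroxyphenyl)ethanone | CC(=O)c1cc(O)ccc1O | starting material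
2 | 1-[2-hydroxy-5-(triisopropylsilyloxy)phenyl]ethanone | CC(=O)c1cc(O[Si](C(C)C)(C(C)C)C(C)C)ccc1O | intermediate
3 | 1-[2-(benzyloxy)-5-(triisopropylsilyloxy)phenyl]ethanone | CC(=O)c1cc(O[Si](C(C)C)(C(C)C)C(C)C)ccc1OCc1ccccc1 | intermediate
4 | 1-[2-(benzyloxy)-5-(triisopropylsilyloxy)phenyl]-2-bromoethanone | O=C(CBr)c1cc(O[Si](C(C)C)(C(C)C)C(C)C)ccc1OCc1ccccc1 | intermediate
5 | 1-[2-(benzyloxy)-5-hydroxyphenyl]-2-bromoethanone | O=C(CBr)c1cc(O)ccc1OCc1ccccc1 | intermediate
6 | 5-methoxynaphthalen-1-ol | COc1cccc2c(O)cccc12 | starting material
7 | 4-bromo-5-methoxynaphthalen-1-ol | COc1cccc2c(O)ccc(Br)c12 | intermediate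
8 | 2-ethenyl-4,4,5,5-tetramethyl-1,3,2-dioxaborolane | C=CB1OC(C)(C)C(C)(C)O1 | starting material
9 | 4-ethenyl-5-methoxynaphthalen-1-ol | C=Cc1ccc(O)c2cccc(OC)c12 | intermediate
10 | (E)-1-[2-(benzyloxy)-5-hydroxyphenyl]-4-(8-methoxy-4-oxonaphthalen-1(4H)-ylidene)butan-1-one (p-quinone methide, formed in the flask, chain turned away from the peri-methoxy group) | COc1cccc2C(=O)C=C/C(=C\CCC(=O)c3cc(O)ccc3OCc3ccccc3)c12 | intermediate
11 | (4R)-8-(benzyloxy)-5-hydroxy-4-(4-hydroxy-8-methoxynaphthalen-1-yl)-3,4-dihydronaphthalen-1(2H)-one | COc1cccc2c(O)ccc([C@H]3CCC(=O)c4c(OCc5ccccc5)ccc(O)c43)c12 | intermediate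
12 | (4R)-5,8-dihydroxy-4-(4-hydroxy-8-methoxynaphthalen-1-yl)-3,4-dihydronaphthalen-1(2H)-one | COc1cccc2c(O)ccc([C@H]3CCC(=O)c4c(O)ccc(O)c43)c12 | target

**Count**
Total steps: 8. Longest linear sequence: 6 (steps 1, 2, 3, 4, 7, 8).

**Steps most likely to fail**

Step 7 (proposed new method). The enantioselective closure may be undercut by racemic pathways (closure catalysed by HBr or by the pyridinium salt, or direct cyclisation of the benzylic radical onto the arene). Vinylnaphthol 9 may also oligomerise under acid before the radical captures it. The fallback separates the two events into known chemistry, setting out from 5 and 9 and returning at 11. First, a photoredox three-component methoxy-alkylation of the vinylarene (fac-Ir(ppy)3, MeOH/MeCN, K2HPO4, blue LEDs, no chiral acid) should trap the benzylic cation as racemic 1-[2-(benzyloxy)-5-hydroxyphenyl]-4-(4-hydroxy-8-methoxynaphthalen-1-yl)-4-methoxybutan-1-one F1. After isolation, F1 is treated with TRIP (10 mol%, enantiomer that gives the (4R) product) in CH2Cl2 at −20 °C. Loss of methanol regenerates quinone methide 10 in the absence of bromide, light and base, and the known acid-catalysed asymmetric Friedel–Crafts 1,6-addition to in-situ-generated p-quinone methides should then give 11.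

Step 5. Bromination may lose regiocontrol (attack at C2, double bromination) or NBS may oxidise the naphthol to a quinone. The fallback avoids electrophilic substitution on the unsymmetrical naphthol and also bypasses step 6; it sets out from 6 and returns at 9. Compound 6 is O-methylated (MeI, K2CO3, acetone) to the symmetrical 1,5-dimethoxynaphthalene F2, where only ortho versus para selectivity remains. Vilsmeier–Haack formylation (POCl3, DMF) should give 4,8-dimethoxynaphthalene-1-carbaldehyde F3. Sodium ethanethiolate in hot DMF should cleave only the methyl ether para to the formyl group, which is the one conjugated with it, giving 4-hydroxy-8-methoxynaphthalene-1-carbaldehyde F4. Wittig methylenation with excess Ph3P=CH2 (Ph3PCH3Br, KOtBu, THF) then gives 9.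

Step 6. Oxidative addition into the naphtholate-bearing, peri-hindered bromide may be slow, so protodebromination competes, and the free vinylnaphthol may polymerise in the hot basic medium. The fallback masks the phenol and couples under neutral conditions; it sets out from 7 and returns at 9. Compound 7 is silylated (TBSCl, imidazole, DMF) to [(4-bromo-5-methoxynaphthalen-1-yl)oxy](tert-butyl)dimethylsilane F5. Stille coupling with tributyl(vinyl)stannane (Pd(PPh3)4, toluene, 100 °C) should give tert-butyl[(4-ethenyl-5-methoxynaphthalen-1-yl)oxy]dimethylsilane F6, which can be stored. Buffered desilylation (TBAF, AcOH, THF, 0 °C) releases 9 immediately before step 7.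

**Further compounds**
F1 | step 7 | racemic 1-[2-(benzyloxy)-5-hydroxyphenyl]-4-(4-hydroxy-8-methoxynaphthalen-1-yl)-4-methoxybutan-1-one | COc1cccc2c(O)ccc(C(OC)CCC(=O)c3cc(O)ccc3OCc3ccccc3)c12
F2 | step 5 | 1,5-dimethoxynaphthalene | COc1cccc2c(OC)cccc12
F3 | step 5 | 4,8-dimethoxynaphthalene-1-carbaldehyde | COc1cccc2c(OC)ccc(C=O)c12
F4 | step 5 | 4-hydroxy-8-methoxynaphthalene-1-carbaldehyde | COc1cccc2c(O)ccc(C=O)c12
F5 | step 6 | [(4-bromo-5-methoxynaphthalen-1-yl)oxy](tert-butyl)dimethylsilane | COc1cccc2c(O[Si](C)(C)C(C)(C)C)ccc(Br)c12
F6 | step 6 | tert-butyl[(4-ethenyl-5-methoxynaphthalen-1-yl)oxy]dimethylsilane | C=Cc1ccc(O[Si](C)(C)C(C)(C)C)c2cccc(OC)c12
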